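(All runs stem from a simulated flask with constants of no real substance; scatter was added.)

The vessel holds two phases: J sits in the second and passes as Z into the first, where X + Z gives E. Part of E moves across as G and is still counted as E.

| flask | X | J | temperature | remark | time | volume of the second phase over the first |
|---|---|---|---|---|---|---|
| dusk | 0.67 M | 1.2 equiv | 25 °C | run made earlier |  |  |
| autumn | 0.67 M | 1.2 equiv | 50 °C | run made earlier |  |  |
| teal | 2.0 M | 1.20 equiv | 30 °C |  | 3.0 d | 1.0 |
| blue | 2.0 M | 1.20 equiv | 70 °C |  | 3.0 d | 1.0 |
| red | 0.50 M | 1.20 equiv | 70 °C |  | 3.0 d | 1.0 |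
| green | 0.50 M | 1.20 equiv | 30 °C |  | 3.0 d | 1.0 |

| run | time / d | E / % |
|---|---|---|
| dusk | 2.50 | 38.4 |
| dusk | 5.00 | 59.5 |
| dusk | 12.0 | 81.5 |
| dusk | 30.0 | 94.5 |
| autumn | 0.625 | 34.4 |
| autumn | 1.25 | 58.9 |
| autumn | 3.00 | 82.9 |
| autumn | 8.00 | 89.5 |

(standard deviation of a reading: 0.5 percentage points)

- what is said of E includes G
- in the second phase: J, G; everything else is in the first
- charges count per volume of the first phase; a concentration in a rate is the amount of a species over the volume of its own phase; every rate counts per litre of the first phase
- the analysis behind the earlier runs scatters by 0.5 percentage points, standard deviation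
- steps thought possible: Z <-> J; X + Z -> E; E <-> G; E -> Q; Z -> D
- the earlier runs hold the two phases in the same ratio of volumes as the flask asked about

* the flasks by amount of E, in percent of the X charged, highest first, at 3.0 d (teal / blue / red / green)
* the same order at 4.0 h (teal / blue / red / green)
* the amount of E, in percent of the X charged of the flask you put first, at 3.0 d
* the amount of E, in percent of the X charged of the flask you put last, at 3.0 d

You need no integral for this, only a clock.

1. Read the heat. Dusk at 5.00 d and autumn at 1.25 d gave nearly the same E, 59.5 % and 58.9 %. So, as a reading, autumn ran 4.00 times as fast as dusk.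

2. Spread that roughly over the temperature. 30 °C lies 0.200 of the way from dusk to autumn, so teal and green should run 1.32 times as fast as dusk.

3. Apply the bench rule, as an assumption: X meets Z at a rate proportional to both, so at fixed equivalents and fixed temperature a doubled charge should halve the time to a given E. That gives 1.97 M⁻¹, the dusk clock, a reduced time: dusk days per day and per molar of c_X at 30 °C.

4. Teal counts 11.8 d, just short of the dusk reading at 12.0 d, so I expect a little under 81.5 %. Green counts 2.95 d, and a straight line between the first two dusk readings gives me 42.2 %.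

5. Now find the border. Autumn's last reading, at 8.00 d, counts 32.0 d on the dusk clock, 1.07 times dusk's last, yet it stands at 89.5 % against 94.5 %. So late in autumn the clock runs ahead of the flask, and I give no clock figure for blue and red at 70 °C.

The forecast says teal > blue > red > green at 3.0 d and blue > red > teal > green at 4.0 h, with 79 % first and 45 % last. Its green stands above mine. It adds: “If Z→D is the real loss, blue could lead.”

The flasks give teal > blue > red > green at 3.0 d and blue > red > teal > green at 4.0 h, with teal at 79.8 % and green at 47.1 %.

Z ⇌ J, rate k1*([Z] - [J]/K1) per volume of the first phase (partition coefficient = 0.580, kL = 1.10 × 10⁻⁵ s⁻¹); X + Z → E (k = 1.80 × 10⁻⁴ M⁻¹ s⁻¹, Ea = 62.0 kJ mol⁻¹); E ⇌ G, rate k3*([E] - [G]/K3) per volume of the first phase (partition coefficient = 0.830, kL = 1.30 × 10⁻⁵ s⁻¹); E → Q (k = 2.90 × 10⁻⁶ s⁻¹, Ea = 116 kJ mol⁻¹); Z → D (k = 2.10 × 10⁻⁵ s⁻¹, Ea = 125 kJ mol⁻¹); (constants at 70 °C) In teal, the half-life of reaction-phase E by turning into Q alone is 590 d, far longer than the 3.0 d of the reading. Put the clock on green read at 8.0 d: it counts 7.88 d on the dusk clock, between the dusk readings 59.5 % and 81.5 %, and that flask gives 74.7 %.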